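**Retrosynthetic overview**
1. The C4 ketone is unmasked last from a spiro-1,3-dithiane. The mask removes any acidic C3–H, so no chalcone can form while the C ring is closed.
2. O1–C2 bond: intramolecular Mitsunobu etherification of an (R)-benzylic carbinol by the A-ring 2-OH, with inversion to (2S).
3. C3–C4 bond: 2-aryl-1,3-dithiane anion plus (S)-styrene oxide, opened at CH2. The only stereocentre is bought here.
4. The 7-O-CMe2CH=CH2 ether comes from Pd-π-allyl O-alkylation. The C8–prenyl bond (key step) comes from an aromatic Claisen [3,3] shift of the same kind of ether on chelated 2,4-dihydroxybenzaldehyde.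
5. Ring order: A and B rings are bought, a temporary dithiane ring is made in step 4, and the pyran C ring, the only skeletal ring built, is made in step 7.

Assumption: the stereocentre in the SMILES reads as (2S), and (S)-styrene oxide of at least 98 % ee is the purchased chiral building block.

**Step 1**
Reactants: 1 2-methylbut-3-en-2-ol; 2 di-tert-butyl dicarbonate
Product: 4 tert-butyl 2-methylbut-3-en-2-yl carbonate, via lithium 2-methylbut-3-en-2-olate 3 (not isolated)
Conditions: n-BuLi (1.05 equiv), THF, −78 → 0 °C; then 2, 0 °C → rt; H2O work-up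
Reagents that add atoms: di-tert-butyl dicarbonate (2), CC(C)(C)OC(=O)OC(=O)OC(C)(C)C
Why: O-acylation of the preformed tertiary alkoxide with Boc2O is irreversible because the tert-butyl carbonate leaving group collapses to CO2 and tert-butoxide; no stereocentre is involved.

**Step 2**
Reactants: 5 2,4-dihydroxybenzaldehyde; 4 tert-butyl 2-methylbut-3-en-2-yl carbonate
Product: 6 2-hydroxy-4-[(2-methylbut-3-en-2-yl)oxy]benzaldehyde
Conditions: 4 (1.5 equiv), Pd(PPh3)4 (3 mol %), THF, 0–5 °C
Reagents that add atoms: tert-butyl 2-methylbut-3-en-2-yl carbonate (4), C=CC(C)(C)OC(=O)OC(C)(C)C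
Why: In this Tsuji–Trost O-allylation Pd(0) ionises 4 with loss of CO2, the released tert-butoxide deprotonates the more acidic non-chelated 4-OH (the 2-OH is hydrogen-bonded to CHO), and the phenoxide attacks the more substituted π-allyl terminus under kinetic control in the cold.

**Step 3 (key step)**
Reactants: 6 2-hydroxy-4-[(2-methylbut-3-en-2-yl)oxy]benzaldehyde
Product: 8 2,4-dihydroxy-3-(3-methylbut-2-en-1-yl)benzaldehyde, via C3-prenyl cyclohexadienone 7 (not isolated)
Conditions: PhNEt2, 140 °C, 2 h, Ar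
Reagents that add atoms: none
Why: The aromatic Claisen rearrangement ([3,3]-sigmatropic shift) delivers the CH2 terminus to carbon and so turns the 1,1-dimethylallyl ether into a prenyl group, while the OH···O=C chelate localises the C3=C4 bond and directs the new C–C bond to C3 (future C8) rather than C5 before dienone 7 tautomerises to the phenol.

**Step 4**
Reactants: 8 2,4-dihydroxy-3-(3-methylbut-2-en-1-yl)benzaldehyde; 9 propane-1,3-dithiol
Product: 10 4-(1,3-dithian-2-yl)-2-(3-methylbut-2-en-1-yl)benzene-1,3-diol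
Conditions: 9 (1.1 equiv), MgBr2·OEt2 (30 mol %), 4 Å MS, Et2O/CH2Cl2, rt, Ar, dark
Reagents that add atoms: propane-1,3-dithiol (9), SCCCS
Why: In this Lewis-acid dithioacetalisation Mg(II) chelated between 2-O and CHO activates the aldehyde but is too mild to cyclise the o-prenylphenol to a chroman, and the product sets up Corey–Seebach umpolung of the future C4.

**Step 5**
Reactants: 10 4-(1,3-dithian-2-yl)-2-(3-methylbut-2-en-1-yl)benzene-1,3-diol; 4 tert-butyl 2-methylbut-3-en-2-yl carbonate
Product: 11 6-(1,3-dithian-2-yl)-3-[(2-methylbut-3-en-2-yl)oxy]-2-(3-methylbut-2-en-1-yl)phenol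
Conditions: 4 (1.3 equiv), Pd(PPh3)4 (5 mol %), THF, 0–5 °C
Reagents that add atoms: tert-butyl 2-methylbut-3-en-2-yl carbonate (4), C=CC(C)(C)OC(=O)OC(C)(C)C
Why: In this second Tsuji–Trost O-allylation the bulky tertiary ether forms preferentially at the OH with one ortho substituent rather than the OH flanked by prenyl and dithianyl, and the electron-rich aryl ether is not re-ionised by Pd(0) in the cold.

**Step 6**
Reactants: 11 6-(1,3-dithian-2-yl)-3-[(2-methylbut-3-en-2-yl)oxy]-2-(3-methylbut-2-en-1-yl)phenol; 12 (S)-styrene oxide [(2S)-2-phenyloxirane]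
Product: 14 (1R)-2-{2-[2-hydroxy-4-[(2-methylbut-3-en-2-yl)oxy]-3-(3-methylbut-2-en-1-yl)phenyl]-1,3-dithian-2-yl}-1-phenylethan-1-ol, via O,C-dilithio dianion 13 (not isolated)
Conditions: n-BuLi (2.2 equiv), THF/DMPU, −78 → −20 °C, 2 h; then 12 (1.2 equiv), −78 → 0 °C; H2O
Reagents that add atoms: (S)-styrene oxide (12), c1ccccc1[C@H]1CO1
Why: In this Corey–Seebach alkylation the first equivalent of base gives the phenoxide, the second removes the ArCH(SR)2 proton, and the carbanion opens the epoxide by SN2 at CH2, so the C–O stereocentre of 12 is carried over untouched (S becomes R only because the CIP ranks of CH2 and Ph swap).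

**Step 7**
Reactants: 14 (1R)-carbinol phenol from step 6
Product: 16 (2S)-7-[(2-methylbut-3-en-2-yl)oxy]-8-(3-methylbut-2-en-1-yl)-2-phenyl-2,3-dihydrospiro[chromene-4,2'-[1,3]dithiane], via alkoxyphosphonium phenoxide 15 (not isolated)
Conditions: PPh3 (1.5 equiv), DIAD (1.5 equiv), THF (0.02 M), 0 °C → rt
Reagents that add atoms: none
Why: In this intramolecular Mitsunobu etherification the phenoxide displaces the activated benzylic oxygen in a 6-exo-tet SN2 with inversion (R → S), which sets C2, and the masked carbonyl rules out E1cB loss to a chalcone.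

**Step 8**
Reactants: 16 (2S)-spiro-dithiane flavan from step 7
Product: 17 griffinone C, (2S)-7-[(2-methylbut-3-en-2-yl)oxy]-8-(3-methylbut-2-en-1-yl)-2-phenyl-2,3-dihydro-4H-chromen-4-one
Conditions: MeI (10 equiv), CaCO3 (5 equiv), MeCN/H2O 9:1, 35–40 °C, dark
Reagents that add atoms: water, O
Why: Alkylative dithiane hydrolysis (S-methylation, ionisation assisted by the o,p-oxygenated ring, capture by water) runs near neutrality and below 40 °C, so both alkenes, the acid- and heat-labile tertiary allyl aryl ether and the base-labile C2 stereocentre survive.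

**Compound list**
1 | 2-methylbut-3-en-2-ol | C=CC(C)(C)O | starting material
2 | di-tert-butyl dicarbonate | CC(C)(C)OC(=O)OC(=O)OC(C)(C)C | starting material
3 | lithium 2-methylbut-3-en-2-olate | C=CC(C)(C)O[Li] | intermediate (not isolated)
4 | tert-butyl 2-methylbut-3-en-2-yl carbonate | C=CC(C)(C)OC(=O)OC(C)(C)C | intermediate
5 | 2,4-dihydroxybenzaldehyde | O=Cc1ccc(O)cc1O | starting material
6 | 2-hydroxy-4-[(2-methylbut-3-en-2-yl)oxy]benzaldehyde | C=CC(C)(C)Oc1ccc(C=O)c(O)c1 | intermediate
7 | 2-hydroxy-3-(3-methylbut-2-en-1-yl)-4-oxocyclohexa-1,5-diene-1-carbaldehyde (racemic, transient) | O=CC1=C(O)C(CC=C(C)C)C(=O)C=C1 | intermediate (not isolated)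
8 | 2,4-dihydroxy-3-(3-methylbut-2-en-1-yl)benzaldehyde | O=Cc1ccc(O)c(CC=C(C)C)c1O | intermediate
9 | propane-1,3-dithiol | SCCCS | starting material
10 | 4-(1,3-dithian-2-yl)-2-(3-methylbut-2-en-1-yl)benzene-1,3-diol | Oc1ccc(C2SCCCS2)c(O)c1CC=C(C)C | intermediate
11 | 6-(1,3-dithian-2-yl)-3-[(2-methylbut-3-en-2-yl)oxy]-2-(3-methylbut-2-en-1-yl)phenol | C=CC(C)(C)Oc1ccc(C2SCCCS2)c(O)c1CC=C(C)C | intermediate
12 | (S)-styrene oxide | c1ccccc1[C@H]1CO1 | starting material
13 | O,C-dilithio dianion of 11 (lithium phenoxide, 2-lithio-1,3-dithiane) | C=CC(C)(C)Oc1ccc(C2([Li])SCCCS2)c(O[Li])c1CC=C(C)C | intermediate (not isolated)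
14 | (1R)-2-{2-[2-hydroxy-4-[(2-methylbut-3-en-2-yl)oxy]-3-(3-methylbut-2-en-1-yl)phenyl]-1,3-dithian-2-yl}-1-phenylethan-1-ol | C=CC(C)(C)Oc1ccc(C2(C[C@@H](O)c3ccccc3)SCCCS2)c(O)c1CC=C(C)C | intermediate
15 | (R)-alkoxy(triphenyl)phosphonium phenoxide zwitterion of 14 | C=CC(C)(C)Oc1ccc(C2(C[C@@H](O[P+](c3ccccc3)(c3ccccc3)c3ccccc3)c3ccccc3)SCCCS2)c([O-])c1CC=C(C)C | intermediate (not isolated)
16 | (2S)-7-[(2-methylbut-3-en-2-yl)oxy]-8-(3-methylbut-2-en-1-yl)-2-phenyl-2,3-dihydrospiro[chromene-4,2'-[1,3]dithiane] | C=CC(C)(C)Oc1ccc2c(c1CC=C(C)C)O[C@H](c1ccccc1)CC23SCCCS3 | intermediate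
17 | griffinone C | C=CC(C)(C)Oc1ccc2c(c1CC=C(C)C)O[C@H](c1ccccc1)CC2=O | target

**Total step count:** 8
**Longest linear sequence:** 8 steps (1 → 4 → 6 → 8 → 10 → 11 → 14 → 16 → 17), or 7 steps from 2,4-dihydroxybenzaldehyde 5.

**Three steps most likely to fail**

Step 6 (dianion formation). The ortho phenoxide makes the dithiane C–H less acidic, and the allylic-benzylic CH2 of the prenyl group could compete for base. The fallback sets out from 11 and comes back at 14.
- The phenol is masked first with NaH and SEMCl in THF at 0 °C to give the SEM ether F2.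
- One equivalent of n-BuLi (THF, −30 °C) then has to make only a monoanion, helped by coordination to the OCH2O unit. This gives the lithiodithiane F3.
- F3 opens 12 at CH2 to give the SEM-protected (R)-carbinol F4.
- TBAF in THF/DMPU at 40–45 °C frees the phenol without acid and below the Claisen temperature, giving 14.

Step 5 (site selectivity between two phenols, and a Pd catalyst next to a dithiane). The fallback sets out from 8 and comes back at 11.
- The order of events is swapped. The Pd-π-allyl etherification with 4 is run on aldehyde 8 itself, where the 2-OH is tied up in the chelate and only the 4-OH can react. This gives the fully substituted salicylaldehyde F1.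
- The dithiane is then introduced without Brønsted acid, using 1,3-bis(trimethylsilylsulfanyl)propane (C[Si](C)(C)SCCCS[Si](C)(C)C) and catalytic ZnI2 in Et2O at 0 °C. Silicon takes up the carbonyl oxygen and the product is 11.

Step 7 (SN2 by a hindered phenol at an ionisable benzylic carbinol, with a risk of ee erosion or styrene formation). The fallback sets out from 11 and comes back at 16, and it makes the two ring bonds in the reverse order.
- Phenol 11 undergoes an intermolecular Mitsunobu reaction with purchased (S)-2-chloro-1-phenylethanol (O[C@@H](c1ccccc1)CCl) using PPh3 and DIAD in concentrated toluene, 0 °C → rt. The β-chlorine destabilises a benzylic cation and enforces inversion, giving the (R)-2-chloro-1-phenylethyl aryl ether F5.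
- n-BuLi (1.05 equiv, THF, −78 °C) forms the lithiodithiane F6.
- On warming, F6 closes the C3–C4 bond by 6-exo-tet displacement of chloride without touching the stereocentre, giving 16.

**Further compounds**
F1 | step 5 | 2-hydroxy-4-[(2-methylbut-3-en-2-yl)oxy]-3-(3-methylbut-2-en-1-yl)benzaldehyde | C=CC(C)(C)Oc1ccc(C=O)c(O)c1CC=C(C)C
F2 | step 6 | 2-{4-[(2-methylbut-3-en-2-yl)oxy]-3-(3-methylbut-2-en-1-yl)-2-{[2-(trimethylsilyl)ethoxy]methoxy}phenyl}-1,3-dithiane (SEM ether of 11) | C=CC(C)(C)Oc1ccc(C2SCCCS2)c(OCOCC[Si](C)(C)C)c1CC=C(C)C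
F3 | step 6 | 2-lithio-1,3-dithiane derived from F2 | C=CC(C)(C)Oc1ccc(C2([Li])SCCCS2)c(OCOCC[Si](C)(C)C)c1CC=C(C)C
F4 | step 6 | (1R)-2-{2-[4-[(2-methylbut-3-en-2-yl)oxy]-3-(3-methylbut-2-en-1-yl)-2-{[2-(trimethylsilyl)ethoxy]methoxy}phenyl]-1,3-dithian-2-yl}-1-phenylethan-1-ol | C=CC(C)(C)Oc1ccc(C2(C[C@@H](O)c3ccccc3)SCCCS2)c(OCOCC[Si](C)(C)C)c1CC=C(C)C
F5 | step 7 | 2-{2-[(1R)-2-chloro-1-phenylethoxy]-4-[(2-methylbut-3-en-2-yl)oxy]-3-(3-methylbut-2-en-1-yl)phenyl}-1,3-dithiane | C=CC(C)(C)Oc1ccc(C2SCCCS2)c(O[C@H](c3ccccc3)CCl)c1CC=C(C)C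
F6 | step 7 | 2-lithio-1,3-dithiane derived from F5 | C=CC(C)(C)Oc1ccc(C2([Li])SCCCS2)c(O[C@H](c3ccccc3)CCl)c1CC=C(C)C
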